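## Retrosynthetic overview

- Numbering follows the isoflavanone (O1, C2, C3, C4; ring A C4a–C8a; ring B C1'–C6'). The route rests on the free 4'-OH of ring B, para to C1': with a leaving group on the benzylic carbon, ring B becomes a latent para-quinone methide whose exocyclic carbon is C3, so C3 is the electrophile and C4 can be the nucleophile.
- 28 ⇐ 27 by cleavage of the MOM ethers at O5 and O7. 27 ⇐ 25 by the C3–C4 bond of ring C: C4 is the carbene-bound acyl anion of the ring-A aldehyde, C3 the exocyclic carbon of the quinone methide released from a benzylic p-tolyl sulfone.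
- 25 ⇐ ring-A salicylaldehyde 8 + ring-B styrene oxide 21 (O1–C2 by phenoxide opening), then OH → SO2Tol and removal of the 4'-O-allyl group.
- 8 ⇐ 5-bromoresorcinol: prenylation between the two MOM ethers, Br → OH, then ortho-formylation of the symmetric phenol, which fixes the 6-prenyl pattern. 21 ⇐ 4-bromo-3-methoxyphenol: iodination between the two oxygens, Suzuki coupling with the (E)-alkenylboronate from 3-methylbut-1-yne, formylation, ylide epoxidation.
- Ring order: rings A and B come from the starting materials; ring C is the only ring formed, in the key step, which also sets C3.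

Key step: step 16

Assumption: the sense of induction of the aminoindanol triazolylidene on this new substrate class cannot be derived with certainty; the (5aR,10bS) catalyst is written, and its (5aS,10bR) antipode is to be used instead if a test run shows that it is the one leading to 3S.

## Route

Step 1
Reactants: 1 5-bromoresorcinol
Product: 2 1-bromo-3,5-bis(methoxymethoxy)benzene
Conditions: MOMCl, i-Pr2NEt, CH2Cl2, 0 °C → rt
Reagents that add atoms: chloromethyl methyl ether, COCCl
Why: O-alkylation of both phenols gives the bis-acetal, whose two MOM groups are the directing groups for step 2; the aryl bromide is inert.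

Step 2
Reactants: 2 1-bromo-3,5-bis(methoxymethoxy)benzene; 3 prenyl bromide (1-bromo-3-methylbut-2-ene)
Product: 6 5-bromo-1,3-bis(methoxymethoxy)-2-(3-methylbut-2-enyl)benzene, via aryllithium 4 (not isolated), via arylcopper 5 (not isolated)
Conditions: LiN(i-Pr)2 (LDA), THF, −78 °C; CuBr·SMe2, −78 → −40 °C; 3, −40 °C → rt
Reagents that add atoms: none
Why: Directed ortho-metalation removes the C–H flanked by both MOM ethers (an amide base does not exchange the bromide), and the arylcopper should substitute prenyl bromide at the primary carbon (SN2 rather than SN2').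

Step 3
Reactants: 6 5-bromo-1,3-bis(methoxymethoxy)-2-(3-methylbut-2-enyl)benzene
Product: 7 3,5-bis(methoxymethoxy)-4-(3-methylbut-2-enyl)phenol
Conditions: Pd2(dba)3 (2 mol %), 2-di-tert-butylphosphino-2',4',6'-triisopropylbiphenyl (8 mol %), KOH, 1,4-dioxane–H2O, 100 °C; then aq citric acid to pH 6
Reagents that add atoms: potassium hydroxide, [K+].[OH-]
Why: Palladium-catalysed hydroxylation of an unhindered aryl bromide with hydroxide; MOM ethers and the prenyl group tolerate hot aqueous base.

Step 4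
Reactants: 7 3,5-bis(methoxymethoxy)-4-(3-methylbut-2-enyl)phenol
Product: 8 6-hydroxy-2,4-bis(methoxymethoxy)-3-(3-methylbut-2-enyl)benzaldehyde
Conditions: MgCl2, Et3N, (CH2O)n, MeCN, 75 °C
Reagents that add atoms: paraformaldehyde (as formaldehyde), C=O
Why: Casnati–Skattebøl ortho-formylation: the magnesium phenoxide delivers formaldehyde only ortho to the free OH, and the two ortho positions of 7 are equivalent, so a single aldehyde with the prenyl group between the MOM ethers should form.

Step 5
Reactants: 9 4-bromo-3-methoxyphenol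
Product: 10 1-bromo-2-methoxy-4-(methoxymethoxy)benzene
Conditions: MOMCl, i-Pr2NEt, CH2Cl2, 0 °C → rt
Reagents that add atoms: chloromethyl methyl ether, COCCl
Why: O-alkylation installs the MOM ether that, together with the methoxy group, directs the metalation of step 6.

Step 6
Reactants: 10 1-bromo-2-methoxy-4-(methoxymethoxy)benzene
Product: 12 1-bromo-3-iodo-2-methoxy-4-(methoxymethoxy)benzene, via aryllithium 11 (not isolated)
Conditions: LiN(i-Pr)2 (LDA), THF, −78 °C; cannulated into I2, THF, −78 °C → rt; aq Na2S2O3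
Reagents that add atoms: iodine, II
Why: Directed ortho-metalation at the C–H between OMe and OMOM (two cooperating directing groups, C–Br untouched at −78 °C), then iodine quench, places the halogen at the future C3'.

Step 7
Reactants: 13 3-methylbut-1-yne
Product: 14 (E)-4,4,5,5-tetramethyl-2-(3-methylbut-1-enyl)-1,3,2-dioxaborolane
Conditions: pinacolborane, Cp2Zr(H)Cl (5 mol %), CH2Cl2, sealed tube, rt
Reagents that add atoms: pinacolborane, B1OC(C)(C)C(C)(C)O1
Why: Zirconium-catalysed hydroboration of a terminal alkyne is a syn, anti-Markovnikov addition, which fixes the E geometry.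

Step 8
Reactants: 12 1-bromo-3-iodo-2-methoxy-4-(methoxymethoxy)benzene; 14 (E)-4,4,5,5-tetramethyl-2-(3-methylbut-1-enyl)-1,3,2-dioxaborolane
Product: 15 1-bromo-2-methoxy-4-(methoxymethoxy)-3-[(E)-3-methylbut-1-enyl]benzene
Conditions: Pd(PPh3)4 (5 mol %), 2 M aq K2CO3, DME, 70 °C
Reagents that add atoms: none
Why: Suzuki–Miyaura coupling; oxidative addition into C–I is much faster than into C–Br with this catalyst, and the alkene geometry is retained.

Step 9
Reactants: 15 1-bromo-2-methoxy-4-(methoxymethoxy)-3-[(E)-3-methylbut-1-enyl]benzene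
Product: 18 2-methoxy-4-(methoxymethoxy)-3-[(E)-3-methylbut-1-enyl]benzaldehyde, via aryllithium 16 (not isolated), via lithium hemiaminolate 17 (not isolated)
Conditions: n-BuLi, THF, −78 °C; DMF, −78 → 0 °C; then H2O
Reagents that add atoms: N,N-dimethylformamide, CN(C)C=O
Why: Bromine–lithium exchange at −78 °C is faster than any deprotonation or addition to the styrene, and formylation of the aryllithium with DMF gives the aldehyde at the future C1'.

Step 10
Reactants: 18 2-methoxy-4-(methoxymethoxy)-3-[(E)-3-methylbut-1-enyl]benzaldehyde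
Product: 19 4-hydroxy-2-methoxy-3-[(E)-3-methylbut-1-enyl]benzaldehyde
Conditions: 2 M aq HCl, MeOH–THF, rt
Reagents that add atoms: none
Why: Acid-catalysed cleavage of the aryl MOM acetal; the para-formyl group keeps the styrenyl double bond unreactive toward dilute acid.

Step 11
Reactants: 19 4-hydroxy-2-methoxy-3-[(E)-3-methylbut-1-enyl]benzaldehyde
Product: 20 2-methoxy-3-[(E)-3-methylbut-1-enyl]-4-(prop-2-enyloxy)benzaldehyde
Conditions: allyl bromide, K2CO3, DMF, rt
Reagents that add atoms: allyl bromide, C=CCBr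
Why: Williamson etherification; the allyl ether survives the basic steps that follow and can be removed later without touching the ring-A MOM ethers.

Step 12
Reactants: 20 2-methoxy-3-[(E)-3-methylbut-1-enyl]-4-(prop-2-enyloxy)benzaldehyde
Product: 21 2-{2-methoxy-3-[(E)-3-methylbut-1-enyl]-4-(prop-2-enyloxy)phenyl}oxirane (racemic)
Conditions: Me3S+ I−, KOt-Bu, DMSO–THF, 0 °C → rt; used crude
Reagents that add atoms: trimethylsulfonium iodide, C[S+](C)C.[I-]
Why: Corey–Chaykovsky epoxidation transfers CH2 to the aldehyde only and leaves both C=C bonds alone; the epoxide carbon is racemic, which is of no consequence because this centre becomes planar in 26.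

Step 13
Reactants: 8 6-hydroxy-2,4-bis(methoxymethoxy)-3-(3-methylbut-2-enyl)benzaldehyde; 21 2-{2-methoxy-3-[(E)-3-methylbut-1-enyl]-4-(prop-2-enyloxy)phenyl}oxirane
Product: 22 6-[2-hydroxy-2-{2-methoxy-3-[(E)-3-methylbut-1-enyl]-4-(prop-2-enyloxy)phenyl}ethoxy]-2,4-bis(methoxymethoxy)-3-(3-methylbut-2-enyl)benzaldehyde (racemic)
Conditions: K2CO3 (0.5 equiv), DMF, 70 °C
Reagents that add atoms: none
Why: Base-mediated SN2 opening of the epoxide by the salicylaldehyde phenoxide at the unhindered terminal carbon forms the O1–C2 ether and leaves the benzylic carbinol (racemic).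

Step 14
Reactants: 22 the benzylic alcohol of step 13
Product: 24 6-[2-{2-methoxy-3-[(E)-3-methylbut-1-enyl]-4-(prop-2-enyloxy)phenyl}-2-(4-methylphenylsulfonyl)ethoxy]-2,4-bis(methoxymethoxy)-3-(3-methylbut-2-enyl)benzaldehyde (racemic), via benzylic mesylate 23 (not isolated)
Conditions: Ms2O, i-Pr2NEt, CH2Cl2, −20 °C; then p-TolSO2Na, DMF, −20 °C → rt
Reagents that add atoms: sodium p-toluenesulfinate, Cc1ccc(S(=O)[O-])cc1.[Na+]
Why: Nucleophilic substitution: the electron-rich secondary benzylic mesylate ionises easily and is captured at sulfur by sulfinate to give the sulfone (racemic), while the amine buffer keeps the MOM ethers and the aldehyde intact.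

Step 15
Reactants: 24 the 4'-O-allyl sulfone of step 14
Product: 25 6-[2-{4-hydroxy-2-methoxy-3-[(E)-3-methylbut-1-enyl]phenyl}-2-(4-methylphenylsulfonyl)ethoxy]-2,4-bis(methoxymethoxy)-3-(3-methylbut-2-enyl)benzaldehyde (racemic)
Conditions: Pd(PPh3)4 (5 mol %), p-TolSO2H, THF, rt
Reagents that add atoms: none
Why: Tsuji–Trost deallylation with sulfinic acid as the allyl acceptor runs without base, so the freed 4'-phenol stays protonated and does not expel the benzylic sulfinate.

Step 16
Reactants: 25 the 4'-hydroxy sulfone of step 15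
Product: 27 (3S)-3-{4-hydroxy-2-methoxy-3-[(E)-3-methylbut-1-enyl]phenyl}-5,7-bis(methoxymethoxy)-6-(3-methylbut-2-enyl)-2,3-dihydro-4H-chromen-4-one, via quinone methide 26 (not isolated)
Conditions: (5aR,10bS)-2-(pentafluorophenyl)-5a,10b-dihydro-4H,6H-indeno[2,1-b][1,2,4]triazolo[4,3-d][1,4]oxazin-2-ium tetrafluoroborate (20 mol %), powdered K2CO3 (1.2 equiv), 4 Å molecular sieves, CH2Cl2 (0.02 M), 0 °C
Reagents that add atoms: none
Why: Proposed new method: K2CO3 deprotonates the 4'-OH of 25 and the phenoxide expels p-toluenesulfinate to give quinone methide 26, whose exocyclic carbon is the future C3, while the triazolylidene adds to the ring-A aldehyde and forms the Breslow intermediate, whose nucleophilic C4 adds 1,6 to that carbon; ring B rearomatises to the 4'-phenoxide and loss of the carbene from the tetrahedral adduct gives the C4 ketone. The closest known reaction types are the enantioselective intramolecular Stetter cyclisation of O-tethered salicylaldehydes to 3-substituted chroman-4-ones and the carbene-catalysed 1,6-addition of aldehydes to stable para-quinone methides; a tethered quinone methide released in the flask from a sulfone has not been used as the acceptor. Ring C closes in a 6-exo-trig mode (C4 onto C3, the C3=C1' bond lying outside the new ring). C3 is the only new stereocentre; the racemic centre of 25 is erased in planar 26, and the face of the exocyclic carbon that is attacked is chosen by the aminoindanol backbone of the carbene in the cyclic transition state, so both enantiomers of 25 should converge on (3S)-27. The step needs the intramolecular 1,6-addition to outrun tautomerisation of 26 to the aryl enol ether, return of sulfinate and intermolecular attack, which the six-membered transition state, high dilution and slow heterogeneous release of 26 are meant to secure, and it needs a single geometry of 26, which the 2'-methoxy group should enforce by turning the CH2O arm toward C6'. The weak, insoluble base is chosen so that the acidic C3–H of 27 is not removed.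

Step 17
Reactants: 27 the 5,7-di-O-MOM isoflavanone of step 16
Product: 28 (3S)-5,7-dihydroxy-3-{4-hydroxy-2-methoxy-3-[(E)-3-methylbut-1-enyl]phenyl}-6-(3-methylbut-2-enyl)-2,3-dihydro-4H-chromen-4-one
Conditions: 3 M aq HCl, MeOH, 0 °C → rt, short reaction time
Reagents that add atoms: none
Why: Acid-catalysed cleavage of the two aryl MOM acetals; dilute acid at low temperature should neither enolise C3 nor cyclise the prenyl or styrenyl side chains onto the neighbouring phenols.

## Compound list

1 | 5-bromoresorcinol | Oc1cc(O)cc(Br)c1 | starting material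
2 | 1-bromo-3,5-bis(methoxymethoxy)benzene | COCOc1cc(Br)cc(OCOC)c1 | intermediate
3 | prenyl bromide (1-bromo-3-methylbut-2-ene) | CC(C)=CCBr | starting material
4 | [4-bromo-2,6-bis(methoxymethoxy)phenyl]lithium (not isolated) | [Li]c1c(OCOC)cc(Br)cc1OCOC | intermediate
5 | [4-bromo-2,6-bis(methoxymethoxy)phenyl]copper (not isolated) | [Cu]c1c(OCOC)cc(Br)cc1OCOC | intermediate
6 | 5-bromo-1,3-bis(methoxymethoxy)-2-(3-methylbut-2-enyl)benzene | COCOc1cc(Br)cc(OCOC)c1CC=C(C)C | intermediate
7 | 3,5-bis(methoxymethoxy)-4-(3-methylbut-2-enyl)phenol | COCOc1cc(O)cc(OCOC)c1CC=C(C)C | intermediate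
8 | 6-hydroxy-2,4-bis(methoxymethoxy)-3-(3-methylbut-2-enyl)benzaldehyde | COCOc1cc(O)c(C=O)c(OCOC)c1CC=C(C)C | intermediate
9 | 4-bromo-3-methoxyphenol | COc1cc(O)ccc1Br | starting material
10 | 1-bromo-2-methoxy-4-(methoxymethoxy)benzene | COCOc1ccc(Br)c(OC)c1 | intermediate
11 | [3-bromo-2-methoxy-6-(methoxymethoxy)phenyl]lithium (not isolated) | [Li]c1c(OCOC)ccc(Br)c1OC | intermediate
12 | 1-bromo-3-iodo-2-methoxy-4-(methoxymethoxy)benzene | COCOc1ccc(Br)c(OC)c1I | intermediate
13 | 3-methylbut-1-yne | CC(C)C#C | starting material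
14 | (E)-4,4,5,5-tetramethyl-2-(3-methylbut-1-enyl)-1,3,2-dioxaborolane | CC(C)/C=C/B1OC(C)(C)C(C)(C)O1 | intermediate
15 | 1-bromo-2-methoxy-4-(methoxymethoxy)-3-[(E)-3-methylbut-1-enyl]benzene | COCOc1ccc(Br)c(OC)c1/C=C/C(C)C | intermediate
16 | {2-methoxy-4-(methoxymethoxy)-3-[(E)-3-methylbut-1-enyl]phenyl}lithium (not isolated) | [Li]c1ccc(OCOC)c(/C=C/C(C)C)c1OC | intermediate
17 | lithium (dimethylamino){2-methoxy-4-(methoxymethoxy)-3-[(E)-3-methylbut-1-enyl]phenyl}methanolate (not isolated) | [Li]OC(N(C)C)c1ccc(OCOC)c(/C=C/C(C)C)c1OC | intermediate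
18 | 2-methoxy-4-(methoxymethoxy)-3-[(E)-3-methylbut-1-enyl]benzaldehyde | COCOc1ccc(C=O)c(OC)c1/C=C/C(C)C | intermediate
19 | 4-hydroxy-2-methoxy-3-[(E)-3-methylbut-1-enyl]benzaldehyde | COc1c(C=O)ccc(O)c1/C=C/C(C)C | intermediate
20 | 2-methoxy-3-[(E)-3-methylbut-1-enyl]-4-(prop-2-enyloxy)benzaldehyde | COc1c(C=O)ccc(OCC=C)c1/C=C/C(C)C | intermediate
21 | 2-{2-methoxy-3-[(E)-3-methylbut-1-enyl]-4-(prop-2-enyloxy)phenyl}oxirane (racemic) | COc1c(C2CO2)ccc(OCC=C)c1/C=C/C(C)C | intermediate
22 | 6-[2-hydroxy-2-{2-methoxy-3-[(E)-3-methylbut-1-enyl]-4-(prop-2-enyloxy)phenyl}ethoxy]-2,4-bis(methoxymethoxy)-3-(3-methylbut-2-enyl)benzaldehyde (racemic) | COc1c(C(O)COc2cc(OCOC)c(CC=C(C)C)c(OCOC)c2C=O)ccc(OCC=C)c1/C=C/C(C)C | intermediate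
23 | methanesulfonate of 22 at the benzylic oxygen (racemic, not isolated) | COc1c(C(COc2cc(OCOC)c(CC=C(C)C)c(OCOC)c2C=O)OS(C)(=O)=O)ccc(OCC=C)c1/C=C/C(C)C | intermediate
24 | 6-[2-{2-methoxy-3-[(E)-3-methylbut-1-enyl]-4-(prop-2-enyloxy)phenyl}-2-(4-methylphenylsulfonyl)ethoxy]-2,4-bis(methoxymethoxy)-3-(3-methylbut-2-enyl)benzaldehyde (racemic) | COc1c(C(COc2cc(OCOC)c(CC=C(C)C)c(OCOC)c2C=O)S(=O)(=O)c2ccc(C)cc2)ccc(OCC=C)c1/C=C/C(C)C | intermediate
25 | 6-[2-{4-hydroxy-2-methoxy-3-[(E)-3-methylbut-1-enyl]phenyl}-2-(4-methylphenylsulfonyl)ethoxy]-2,4-bis(methoxymethoxy)-3-(3-methylbut-2-enyl)benzaldehyde (racemic; key-step precursor) | COc1c(C(COc2cc(OCOC)c(CC=C(C)C)c(OCOC)c2C=O)S(=O)(=O)c2ccc(C)cc2)ccc(O)c1/C=C/C(C)C | intermediate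
26 | 6-(2-{2-methoxy-3-[(E)-3-methylbut-1-enyl]-4-oxocyclohexa-2,5-dien-1-ylidene}ethoxy)-2,4-bis(methoxymethoxy)-3-(3-methylbut-2-enyl)benzaldehyde (ring-B para-quinone methide, not isolated) | COC1=C(/C=C/C(C)C)C(=O)C=CC1=CCOc1cc(OCOC)c(CC=C(C)C)c(OCOC)c1C=O | intermediate
27 | (3S)-3-{4-hydroxy-2-methoxy-3-[(E)-3-methylbut-1-enyl]phenyl}-5,7-bis(methoxymethoxy)-6-(3-methylbut-2-enyl)-2,3-dihydro-4H-chromen-4-one | COc1c([C@H]2COc3cc(OCOC)c(CC=C(C)C)c(OCOC)c3C2=O)ccc(O)c1/C=C/C(C)C | intermediate
28 | (3S)-5,7-dihydroxy-3-{4-hydroxy-2-methoxy-3-[(E)-3-methylbut-1-enyl]phenyl}-6-(3-methylbut-2-enyl)-2,3-dihydro-4H-chromen-4-one | COc1c([C@H]2COc3cc(O)c(CC=C(C)C)c(O)c3C2=O)ccc(O)c1/C=C/C(C)C | target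

## Step count and risk

Total step count: 17.
Longest linear sequence: 12 steps (from 9 to 28: steps 5, 6, 8, 9, 10, 11, 12, 13, 14, 15, 16, 17).

**1. Step 16 (proposed new method).**
What may go wrong:
- The carbene may add too slowly to the hindered, electron-rich 2,6-dioxygenated aldehyde.
- The quinone methide may tautomerise to the enol ether or oligomerise before it is trapped.
- Facial selectivity may be poor.
- The base may epimerise C3 after ring closure.

Fallback with known chemistry, setting out from 8 and 15 and coming back at 28: ring C is closed as an isoflavone and C3 is set by reduction.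
- Aldehyde 8 with MeMgBr (THF, 0 °C) should give 2-(1-hydroxyethyl)-3,5-bis(methoxymethoxy)-4-(3-methylbut-2-enyl)phenol F1, and MnO2 (CH2Cl2) should oxidise it to 1-[6-hydroxy-2,4-bis(methoxymethoxy)-3-(3-methylbut-2-enyl)phenyl]ethanone F2.
- DMF dimethyl acetal (90 °C) should convert F2 into the enaminone (E)-3-(dimethylamino)-1-[6-hydroxy-2,4-bis(methoxymethoxy)-3-(3-methylbut-2-enyl)phenyl]prop-2-en-1-one F3, and I2/pyridine in CHCl3 should cyclise it to 3-iodo-5,7-bis(methoxymethoxy)-6-(3-methylbut-2-enyl)-4H-chromen-4-one F4.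
- Bromide 15 is borylated (B2pin2, Pd(dppf)Cl2, KOAc, dioxane, 90 °C) to 2-{2-methoxy-4-(methoxymethoxy)-3-[(E)-3-methylbut-1-enyl]phenyl}-4,4,5,5-tetramethyl-1,3,2-dioxaborolane F5.
- Suzuki coupling of F4 with F5 (Pd(PPh3)4, aq K2CO3, DME) should give the isoflavone 3-{2-methoxy-4-(methoxymethoxy)-3-[(E)-3-methylbut-1-enyl]phenyl}-5,7-bis(methoxymethoxy)-6-(3-methylbut-2-enyl)-4H-chromen-4-one F6.
- Asymmetric transfer hydrogenation (RuCl(p-cymene)(TsDPEN), in the antipode that leads to 3S, HCO2H/Et3N) should reduce C2=C3 and then the ketone under dynamic kinetic resolution, giving cis-(3S,4S)-3-{2-methoxy-4-(methoxymethoxy)-3-[(E)-3-methylbut-1-enyl]phenyl}-5,7-bis(methoxymethoxy)-6-(3-methylbut-2-enyl)chroman-4-ol F7.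
- Dess–Martin periodinane buffered with NaHCO3 should return the ketone without touching C3, giving (3S)-3-{2-methoxy-4-(methoxymethoxy)-3-[(E)-3-methylbut-1-enyl]phenyl}-5,7-bis(methoxymethoxy)-6-(3-methylbut-2-enyl)-2,3-dihydro-4H-chromen-4-one F8.
- The conditions of step 17 then remove all three MOM groups and give 28.

**2. Step 13.**
What may go wrong:
- The electron-rich aryl group may steer the phenoxide to the benzylic carbon.
- The epoxide may rearrange to the arylacetaldehyde.
- The hydrogen-bonded salicylaldehyde phenoxide may react too slowly.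

Fallback, setting out from 20 and 8 and coming back at 24: the sulfone is installed on the ring-B fragment first and the ether is made by conjugate addition.
- NaBH4 (MeOH, 0 °C) reduces 20 to {2-methoxy-3-[(E)-3-methylbut-1-enyl]-4-(prop-2-enyloxy)phenyl}methanol F9.
- p-TolSO2H (CH2Cl2, rt; acid-promoted SN1 substitution of the electron-rich benzylic alcohol) should give 2-methoxy-3-[(E)-3-methylbut-1-enyl]-1-[(4-methylphenylsulfonyl)methyl]-4-(prop-2-enyloxy)benzene F10.
- Mannich-type methylenation (N,N,N',N'-tetramethyldiaminomethane, Ac2O, DMF, 60 °C) should give the vinyl sulfone 2-methoxy-3-[(E)-3-methylbut-1-enyl]-1-[1-(4-methylphenylsulfonyl)ethenyl]-4-(prop-2-enyloxy)benzene F11.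
- Oxa-Michael addition of phenol 8 to F11 (catalytic Cs2CO3, MeCN, rt) should give 24 directly.

**3. Step 14.**
What may go wrong:
- The ionised mesylate may lose a proton to give the aryl enol ether.
- Sulfinate may attack through oxygen.

Fallback, setting out from 22 and coming back at 25: the order is reversed so that the sulfinate enters through the phenol-assisted benzylic cation.
- Pd(PPh3)4 with morpholine (THF, rt) removes the allyl group from 22 and should give 6-[2-hydroxy-2-{4-hydroxy-2-methoxy-3-[(E)-3-methylbut-1-enyl]phenyl}ethoxy]-2,4-bis(methoxymethoxy)-3-(3-methylbut-2-enyl)benzaldehyde F12.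
- p-TolSO2H (CH2Cl2, rt) should then condense with the para-hydroxybenzylic alcohol of F12, the usual way such sulfones are made, and give 25.

## Further compounds

F1 | step 16 | 2-(1-hydroxyethyl)-3,5-bis(methoxymethoxy)-4-(3-methylbut-2-enyl)phenol (racemic) | COCOc1cc(O)c(C(C)O)c(OCOC)c1CC=C(C)C
F2 | step 16 | 1-[6-hydroxy-2,4-bis(methoxymethoxy)-3-(3-methylbut-2-enyl)phenyl]ethanone | COCOc1cc(O)c(C(C)=O)c(OCOC)c1CC=C(C)C
F3 | step 16 | (E)-3-(dimethylamino)-1-[6-hydroxy-2,4-bis(methoxymethoxy)-3-(3-methylbut-2-enyl)phenyl]prop-2-en-1-one | COCOc1cc(O)c(C(=O)/C=C/N(C)C)c(OCOC)c1CC=C(C)C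
F4 | step 16 | 3-iodo-5,7-bis(methoxymethoxy)-6-(3-methylbut-2-enyl)-4H-chromen-4-one | COCOc1cc2occ(I)c(=O)c2c(OCOC)c1CC=C(C)C
F5 | step 16 | 2-{2-methoxy-4-(methoxymethoxy)-3-[(E)-3-methylbut-1-enyl]phenyl}-4,4,5,5-tetramethyl-1,3,2-dioxaborolane | COCOc1ccc(B2OC(C)(C)C(C)(C)O2)c(OC)c1/C=C/C(C)C
F6 | step 16 | 3-{2-methoxy-4-(methoxymethoxy)-3-[(E)-3-methylbut-1-enyl]phenyl}-5,7-bis(methoxymethoxy)-6-(3-methylbut-2-enyl)-4H-chromen-4-one | COCOc1ccc(-c2coc3cc(OCOC)c(CC=C(C)C)c(OCOC)c3c2=O)c(OC)c1/C=C/C(C)C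
F7 | step 16 | cis-(3S,4S)-3-{2-methoxy-4-(methoxymethoxy)-3-[(E)-3-methylbut-1-enyl]phenyl}-5,7-bis(methoxymethoxy)-6-(3-methylbut-2-enyl)chroman-4-ol | COCOc1ccc([C@H]2COc3cc(OCOC)c(CC=C(C)C)c(OCOC)c3[C@H]2O)c(OC)c1/C=C/C(C)C
F8 | step 16 | (3S)-3-{2-methoxy-4-(methoxymethoxy)-3-[(E)-3-methylbut-1-enyl]phenyl}-5,7-bis(methoxymethoxy)-6-(3-methylbut-2-enyl)-2,3-dihydro-4H-chromen-4-one | COCOc1ccc([C@H]2COc3cc(OCOC)c(CC=C(C)C)c(OCOC)c3C2=O)c(OC)c1/C=C/C(C)C
F9 | step 13 | {2-methoxy-3-[(E)-3-methylbut-1-enyl]-4-(prop-2-enyloxy)phenyl}methanol | COc1c(CO)ccc(OCC=C)c1/C=C/C(C)C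
F10 | step 13 | 2-methoxy-3-[(E)-3-methylbut-1-enyl]-1-[(4-methylphenylsulfonyl)methyl]-4-(prop-2-enyloxy)benzene | COc1c(CS(=O)(=O)c2ccc(C)cc2)ccc(OCC=C)c1/C=C/C(C)C
F11 | step 13 | 2-methoxy-3-[(E)-3-methylbut-1-enyl]-1-[1-(4-methylphenylsulfonyl)ethenyl]-4-(prop-2-enyloxy)benzene | COc1c(C(=C)S(=O)(=O)c2ccc(C)cc2)ccc(OCC=C)c1/C=C/C(C)C
F12 | step 14 | 6-[2-hydroxy-2-{4-hydroxy-2-methoxy-3-[(E)-3-methylbut-1-enyl]phenyl}ethoxy]-2,4-bis(methoxymethoxy)-3-(3-methylbut-2-enyl)benzaldehyde (racemic) | COc1c(C(O)COc2cc(OCOC)c(CC=C(C)C)c(OCOC)c2C=O)ccc(O)c1/C=C/C(C)C
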